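**Strategy**

The route rests on opening ring A of the decalin at the C3–C4 bond (drimane numbering). C4 is a quaternary carbon alpha to the carboxyl group and sits 1,3 to the quaternary C10, so a C4 ester enolate can be alkylated by a three-carbon arm (C1–C3) hanging from C10. That single step closes ring A, forms C3–C4 and sets the C4 stereocentre (axial methyl, equatorial carboxyl) under allylic-strain control from C5–H. Its precursor is a carvone-derived ring B cyclohexene carrying the arylmethyl group at C9, methyl and 3-iodopropyl at C10 and a 2-(trimethylsilyl)ethyl propanoate at C5; the silyl-protected 4-methoxyphenol later becomes the epoxy-ene-diol ring.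

Key step: step 15

Remark: decalin atoms carry drimane numbers (C11 = benzylic CH2) and the oxygenated ring primed numbers (C1' carbinol next to the quaternary epoxide carbon C2', C3' epoxide CH, C4' second carbinol, C5' methyl-bearing, C6' alkene CH); the target SMILES is read as both hydroxyls trans to the epoxide oxygen and cis to C11; Ar = 5-methoxy-4-methyl-2-(triisopropylsilyloxy)phenyl, TMSE = 2-(trimethylsilyl)ethyl; hydroboration (step 11) is assumed unselective, so 20–25 are C4 epimer mixtures with C4 left open in their SMILES.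

**Route**

Step 1
Reactants: 1 (R)-carvone
Product: 3 6-methylcarvone (C6 epimer mixture), via lithium dienolate 2 (not isolated)
Conditions: LiN(iPr)2, THF, −78 °C; MeI, −78 → 0 °C
Reagents that add atoms: iodomethane, CI
Why: Kinetic deprotonation at the alpha-prime CH2 (future C10) gives the cross-conjugated dienolate, which is C-methylated in an SN2 enolate alkylation; the new centre need not be controlled because it is re-enolised in step 2.

Step 2
Reactants: 3 6-methylcarvone; 4 1-chloro-3-iodopropane
Product: 6 (5S,6S)-6-(3-chloropropyl)-2,6-dimethyl-5-(prop-1-en-2-yl)cyclohex-2-en-1-one, via lithium enolate 5 (not isolated)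
Conditions: LiN(iPr)2, THF, −78 °C; DMPU, 4, −78 → −20 °C
Reagents that add atoms: none
Why: Enolate alkylation at the C–I end (the chloride is far less reactive) creates the quaternary carbon (future C10); the electrophile approaches the tetrasubstituted enolate on the face opposite the adjacent isopropenyl group, so the chloropropyl arm ends trans and the methyl cis to it, as the trans-decalin requires.

Step 3
Reactants: 7 4-methoxy-3-methylphenol
Product: 8 2-hydroxy-5-methoxy-4-methylbenzaldehyde
Conditions: MgCl2, Et3N, (CH2O)n, MeCN, reflux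
Reagents that add atoms: paraformaldehyde (as formaldehyde), C=O
Why: Magnesium-phenoxide-directed ortho-formylation (Casnati–Skattebøl) is ortho-specific and takes the free ortho position para to the methyl group instead of the one flanked by OH and CH3.

Step 4
Reactants: 8 2-hydroxy-5-methoxy-4-methylbenzaldehyde
Product: 9 5-methoxy-4-methyl-2-(triisopropylsilyloxy)benzaldehyde
Conditions: iPr3SiCl, imidazole, DMF, rt
Reagents that add atoms: chlorotriisopropylsilane, CC(C)[Si](Cl)(C(C)C)C(C)C
Why: Standard phenol silylation; the bulky silyl ether tolerates the organometallic, hydride, oxidative and strongly basic steps ahead and is later removed by fluoride without acid, which matters because a free ortho-phenol beside the C7=C8 alkene would cyclise to a chroman under acid.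

Step 5
Reactants: 9 5-methoxy-4-methyl-2-(triisopropylsilyloxy)benzaldehyde
Product: 10 benzylic alcohol ArCH2OH
Conditions: NaBH4, MeOH/THF, 0 °C
Reagents that add atoms: none
Why: Borohydride reduces the aldehyde chemoselectively to the benzylic alcohol and leaves the aryl silyl ether intact.

Step 6
Reactants: 10 benzylic alcohol ArCH2OH
Product: 12 benzylic chloride ArCH2Cl, via benzylic mesylate 11 (not isolated)
Conditions: MeSO2Cl, Et3N, LiCl, THF, 0 °C → rt
Reagents that add atoms: lithium chloride, [Li+].[Cl-]
Why: The alcohol is mesylated and the benzylic mesylate is displaced in situ by chloride (SN2), which avoids acid that would threaten the aryl silyl ether.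

Step 7
Reactants: 12 benzylic chloride ArCH2Cl; 6 chloropropyl ketone
Product: 14 tertiary allylic alcohol (ArCH2 and OH on the future C9; carbinol configuration open), via benzylmagnesium chloride 13 (not isolated)
Conditions: Mg, THF, 0 °C; CeCl3, THF, −78 °C; 6, −78 → 0 °C; aq. NH4Cl
Reagents that add atoms: none
Why: 1,2-Addition of a benzyl Grignard/organocerium reagent to the hindered enone carbonyl; cerium trichloride suppresses conjugate addition and base-induced side reactions, the primary chloride is inert at low temperature, and the carbinol configuration is irrelevant because C9 becomes trigonal in step 8.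

Step 8
Reactants: 14 tertiary allylic alcohol
Product: 15 transposed enone (C7 ketone; C8=C9 bearing methyl and ArCH2)
Conditions: C5H5NH[CrO3Cl] (pyridinium chlorochromate), 4 Å molecular sieves, CH2Cl2, rt
Reagents that add atoms: pyridinium chlorochromate, [O-][Cr](=O)(=O)Cl.c1cc[nH+]cc1
Why: Babler–Dauben oxidative transposition: the tertiary allylic chromate ester undergoes a [3,3] shift to C7 and is oxidised there, so the C7 carbonyl oxygen comes from the reagent; no stereocentre is formed.

Step 9
Reactants: 15 transposed enone
Product: 16 7β-allylic alcohol (OH cis to the C5 isopropenyl group)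
Conditions: NaBH4, CeCl3·7H2O, MeOH, −40 °C
Reagents that add atoms: none
Why: Luche 1,2-reduction; as in the reduction of carvone to cis-carveol, hydride adds to the C7 carbonyl from the α face (axial attack with the C5 group pseudo-equatorial, or attack anti to that group if it is pseudo-axial), so the hydroxyl ends cis to the isopropenyl group.

Step 10
Reactants: 16 7β-allylic alcohol
Product: 19 ring B cyclohexene with 9α-H and C7=C8, via sulfonylhydrazone adduct 17 (not isolated), via allylic diazene 18 (not isolated)
Conditions: Me2C=N–NHSO2C6H4-2-NO2, PPh3, DEAD, THF, 0 °C → rt; then CF3CH2OH/H2O (1:1), rt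
Reagents that add atoms: none
Why: Mitsunobu displacement by the sulfonylhydrazone nitrogen inverts C7 (17); hydrolysis and loss of 2-nitrobenzenesulfinic acid give the monoalkyl diazene 18, whose retro-ene loss of N2 transfers hydrogen suprafacially to C9 on the α face where nitrogen sat, moving the alkene to C7=C8 and setting 9α-H (arylmethyl cis to the C10 methyl).

Step 11
Reactants: 19 ring B cyclohexene
Product: 21 primary alcohol (C4 epimers), via B-alkyl-9-borabicyclononane 20 (not isolated)
Conditions: 9-borabicyclo[3.3.1]nonane, THF, 0 °C → rt; NaBO3·4H2O, THF/H2O, rt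
Reagents that add atoms: sodium perborate, [Na+].[Na+].O[B-]1(O)OO[B-](O)(O)OO1
Why: Hydroboration–oxidation: the bulky borane adds anti-Markovnikov to the 1,1-disubstituted isopropenyl group much faster than to the hindered trisubstituted C7=C8 alkene, and perborate oxidation is mild enough for the aryl silyl ether; the new C4 centre forms as a mixture that step 15 erases.

Step 12
Reactants: 21 primary alcohol
Product: 23 carboxylic acid (C4 epimers), via aldehyde 22 (not isolated)
Conditions: 2,2,6,6-tetramethylpiperidin-1-oxyl (cat.), PhI(OAc)2, MeCN/H2O, rt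
Reagents that add atoms: water, O
Why: Nitroxyl-catalysed oxidation with PhI(OAc)2 as terminal oxidant takes the primary alcohol through the hydrated aldehyde to the acid without touching the alkene, the alkyl chloride or the silyl ether.

Step 13
Reactants: 23 carboxylic acid
Product: 24 TMSE ester with chloropropyl arm (C4 epimers)
Conditions: Me3SiCH2CH2OH, iPrN=C=NiPr, 4-(dimethylamino)pyridine (cat.), CH2Cl2, 0 °C → rt
Reagents that add atoms: 2-(trimethylsilyl)ethanol, C[Si](C)(C)CCO
Why: Steglich esterification of an α-branched acid with a primary alcohol; the TMSE ester is chosen because it tolerates enolisation, oxidation, basic peroxide, hydride and mild acid, and is finally cleaved at silicon by fluoride, which a hindered C4 methyl ester would not allow next to an epoxide.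

Step 14
Reactants: 24 TMSE ester with chloropropyl arm
Product: 25 iodopropyl cyclohexene propanoate (key-step precursor; C4 epimers)
Conditions: NaI, acetone, reflux
Reagents that add atoms: sodium iodide, [Na+].[I-]
Why: Finkelstein exchange (SN2, driven by precipitation of NaCl) turns the robust chloride, needed to survive the organometallic and alkoxide stages, into the iodide required for ring closure.

Step 15
Reactants: 25 iodopropyl cyclohexene propanoate
Product: 27 aryl decalin TMSE ester, via potassium enolate 26 (not isolated)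
Conditions: KN(SiMe3)2, THF (high dilution), −78 → 0 °C
Reagents that add atoms: none
Why: KN(SiMe3)2 removes the C4 proton of the ester to give potassium enolate 26, whose C4 attacks C3 from the back of the C–I bond in an SN2 displacement. This is an intramolecular ester-enolate alkylation forming a quaternary carbon, a known reaction type. Ring A closes in the 6-exo-tet mode through a chair in which the C1–C3 arm, anchored on C10 cis to C5–H, can reach only one face of the enolate. The new C4 stereocentre is controlled by allylic 1,3-strain: the enolate keeps C5–H in its own plane beside the oxygen-bearing carbon, so the methyl group lies next to C10 and becomes axial (β) while the ester becomes equatorial (α). The step needs facial selectivity at trigonal C4 and C-alkylation in preference to elimination of HI; the first is secured by this rotamer preference together with the fixed C5 and C10 configurations, the second by the primary iodide, the six-membered transition state and the low temperature. The C4 configuration of 25 is immaterial because enolisation destroys it.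

Step 16
Reactants: 27 aryl decalin TMSE ester
Product: 28 phenol
Conditions: Bu4NF (1.1 equiv), AcOH (1.1 equiv), THF, 0 °C
Reagents that add atoms: none
Why: Fluoride cleaves the aryl Si–O bond (phenoxide leaving group) much faster than it attacks the trimethylsilyl group of the hindered ester when one buffered equivalent is used at 0 °C, so the TMSE ester should survive; no acid strong enough to cyclise the phenol onto C7=C8 is present.

Step 17
Reactants: 28 phenol
Product: 29 4,4-dimethoxycyclohexa-2,5-dienone (quinone monoketal)
Conditions: PhI(OAc)2, MeOH, 0 °C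
Reagents that add atoms: methanol, CO
Why: Oxidative dearomatisation of a para-methoxyphenol by a hypervalent iodine reagent; methanol captures the oxidised ring at the methoxy-bearing para carbon to give the dimethyl ketal, while isolated alkenes and the ester are inert.

Step 18
Reactants: 29 quinone monoketal
Product: 30 2',3'-epoxy ketone (epoxide oxygen α, C11 β)
Conditions: tBuOOH, aq. NaOH, N-benzylcinchonidinium or N-benzylcinchoninium chloride (0.2 equiv; whichever pseudoenantiomer gives 30), toluene, 0 °C
Reagents that add atoms: tert-butyl hydroperoxide, CC(C)(C)OO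
Why: Weitz–Scheffer nucleophilic epoxidation under chiral phase-transfer catalysis: the peroxide anion adds to C3', the only unsubstituted beta carbon (C5' carries methyl), and the C2' enolate closes the epoxide; the cinchona ammonium ion pair is expected to select the face of C2'=C3' (reagent control, the decalin centres being remote).

Step 19
Reactants: 30 epoxy ketone
Product: 31 C1' alcohol (OH trans to the epoxide oxygen and cis to C11)
Conditions: NaBH4, CeCl3·7H2O, MeOH, −78 °C
Reagents that add atoms: none
Why: Luche 1,2-reduction of the C1' enone carbonyl; hydride attacks anti to the bulky C11 arm on the adjacent quaternary epoxide carbon, that is, syn to the small epoxide oxygen, in line with the trans preference of cerium-assisted borohydride reduction of cyclic α,β-epoxy ketones; the ester is untouched.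

Step 20
Reactants: 31 epoxy alcohol ketal
Product: 32 4'-oxo epoxy alcohol (hydroxy epoxy enone)
Conditions: p-toluenesulfonic acid monohydrate (cat.), acetone/H2O (10:1), 0 °C → rt
Reagents that add atoms: water, O
Why: Acid-catalysed hydrolysis of the allylic dimethyl ketal (oxocarbenium stabilised by C5'=C6') unmasks the C4' ketone; the epoxy alcohol, the TMSE ester and the trisubstituted alkene tolerate catalytic acid and no stereocentre changes.

Step 21
Reactants: 32 hydroxy epoxy enone
Product: 33 TMSE ester of the target
Conditions: NaBH4, CeCl3·7H2O, MeOH, −78 °C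
Reagents that add atoms: none
Why: Luche 1,2-reduction at C4'; the β face is screened by the C11 arm projecting from C2' (1,3 to C4') and the reagent again follows the trans preference for α,β-epoxy ketones, so hydride arrives syn to the epoxide oxygen and the C4' hydroxyl ends trans to the epoxide and cis to the C1' hydroxyl.

Step 22
Reactants: 33 TMSE ester of the target
Product: 34 target acid CNP0358222.2
Conditions: (Me2N)3S[Me3SiF2], DMF, 0 °C → rt; aq. NH4Cl
Reagents that add atoms: none
Why: Fluoride attacks the silicon of the TMSE group and triggers β-elimination (ethylene, Me3SiF) to free the carboxylate regardless of the steric shielding at C4; this anhydrous, weakly basic fluoride source should leave the epoxide and both allylic alcohols untouched, and no stereocentre is affected.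

**Compound list**

1 | (R)-carvone, (5R)-2-methyl-5-(prop-1-en-2-yl)cyclohex-2-en-1-one | CC1=CC[C@@H](C(C)=C)CC1=O | starting material
2 | kinetic lithium dienolate of 1 (O–Li on C1; C1=C6 and C2=C3, carvone numbering) | CC1=CC[C@@H](C(C)=C)C=C1[O-].[Li+] | intermediate
3 | 6-methylcarvone, (5R)-2,6-dimethyl-5-(prop-1-en-2-yl)cyclohex-2-en-1-one, C6 epimer mixture | CC1=CC[C@@H](C(C)=C)C(C)C1=O | intermediate
4 | 1-chloro-3-iodopropane | ClCCCI | starting material
5 | lithium enolate of 3 (tetrasubstituted C1=C6 enolate) | CC1=CC[C@@H](C(C)=C)C(C)=C1[O-].[Li+] | intermediate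
6 | (5S,6S)-6-(3-chloropropyl)-2,6-dimethyl-5-(prop-1-en-2-yl)cyclohex-2-en-1-one (chloropropyl trans to isopropenyl) | O=C1C(C)=CC[C@@H](C(C)=C)[C@]1(C)CCCCl | intermediate
7 | 4-methoxy-3-methylphenol | COc1ccc(O)cc1C | starting material
8 | 2-hydroxy-5-methoxy-4-methylbenzaldehyde | Cc1cc(O)c(C=O)cc1OC | intermediate
9 | 5-methoxy-4-methyl-2-(triisopropylsilyloxy)benzaldehyde | Cc1cc(O[Si](C(C)C)(C(C)C)C(C)C)c(C=O)cc1OC | intermediate
10 | [5-methoxy-4-methyl-2-(triisopropylsilyloxy)phenyl]methanol (ArCH2OH) | Cc1cc(O[Si](C(C)C)(C(C)C)C(C)C)c(CO)cc1OC | intermediate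
11 | [5-methoxy-4-methyl-2-(triisopropylsilyloxy)phenyl]methyl methanesulfonate | Cc1cc(O[Si](C(C)C)(C(C)C)C(C)C)c(COS(C)(=O)=O)cc1OC | intermediate
12 | [2-(chloromethyl)-4-methoxy-5-methylphenoxy]triisopropylsilane (ArCH2Cl) | Cc1cc(O[Si](C(C)C)(C(C)C)C(C)C)c(CCl)cc1OC | intermediate
13 | ArCH2MgCl, the benzylmagnesium chloride from 12 | Cc1cc(O[Si](C(C)C)(C(C)C)C(C)C)c(C[Mg]Cl)cc1OC | intermediate
14 | 1-(ArCH2)-6-(3-chloropropyl)-2,6-dimethyl-5-(prop-1-en-2-yl)cyclohex-2-en-1-ol; ring centres as in 6, carbinol carbon (future C9) undefined | Cc1cc(O[Si](C(C)C)(C(C)C)C(C)C)c(CC2(O)C(C)=CC[C@@H](C(C)=C)[C@]2(C)CCCCl)cc1OC | intermediate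
15 | 3-(ArCH2)-4-(3-chloropropyl)-2,4-dimethyl-5-(prop-1-en-2-yl)cyclohex-2-en-1-one; chloropropyl trans to isopropenyl (drimane: C7 ketone, C8=C9) | Cc1cc(O[Si](C(C)C)(C(C)C)C(C)C)c(CC2=C(C)C(=O)C[C@@H](C(C)=C)[C@]2(C)CCCCl)cc1OC | intermediate
16 | cyclohex-2-en-1-ol from 15 with OH cis to isopropenyl (7β-OH) | Cc1cc(O[Si](C(C)C)(C(C)C)C(C)C)c(CC2=C(C)[C@@H](O)C[C@@H](C(C)=C)[C@]2(C)CCCCl)cc1OC | intermediate
17 | Mitsunobu adduct: C7 (inverted, 7α) bonded to N(SO2C6H4-2-NO2)–N=CMe2 | Cc1cc(O[Si](C(C)C)(C(C)C)C(C)C)c(CC2=C(C)[C@H](N(N=C(C)C)S(=O)(=O)c3ccccc3[N+](=O)[O-])C[C@@H](C(C)=C)[C@]2(C)CCCCl)cc1OC | intermediate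
18 | 7α-allylic monoalkyl diazene (C7–N=NH) | Cc1cc(O[Si](C(C)C)(C(C)C)C(C)C)c(CC2=C(C)[C@H](N=N)C[C@@H](C(C)=C)[C@]2(C)CCCCl)cc1OC | intermediate
19 | 6-(ArCH2)-5-(3-chloropropyl)-1,5-dimethyl-4-(prop-1-en-2-yl)cyclohex-1-ene; ArCH2 cis to the C5 methyl, chloropropyl trans to isopropenyl (drimane: 9α-H, C7=C8) | Cc1cc(O[Si](C(C)C)(C(C)C)C(C)C)c(C[C@H]2C(C)=CC[C@@H](C(C)=C)[C@]2(C)CCCCl)cc1OC | intermediate
20 | B-alkyl-9-borabicyclo[3.3.1]nonane from 19 (boron on the terminal carbon of the former isopropenyl group; C4 epimers) | Cc1cc(O[Si](C(C)C)(C(C)C)C(C)C)c(C[C@H]2C(C)=CC[C@@H](C(C)CB3C4CCCC3CCC4)[C@]2(C)CCCCl)cc1OC | intermediate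
21 | primary alcohol: 19 with isopropenyl converted into CH(CH3)CH2OH (C4 epimers) | Cc1cc(O[Si](C(C)C)(C(C)C)C(C)C)c(C[C@H]2C(C)=CC[C@@H](C(C)CO)[C@]2(C)CCCCl)cc1OC | intermediate
22 | aldehyde: side chain CH(CH3)CHO (C4 epimers) | Cc1cc(O[Si](C(C)C)(C(C)C)C(C)C)c(C[C@H]2C(C)=CC[C@@H](C(C)C=O)[C@]2(C)CCCCl)cc1OC | intermediate
23 | carboxylic acid: side chain CH(CH3)CO2H (C4 epimers) | Cc1cc(O[Si](C(C)C)(C(C)C)C(C)C)c(C[C@H]2C(C)=CC[C@@H](C(C)C(=O)O)[C@]2(C)CCCCl)cc1OC | intermediate
24 | TMSE 2-[ring B cyclohexenyl]propanoate with 3-chloropropyl arm (C4 epimers) | Cc1cc(O[Si](C(C)C)(C(C)C)C(C)C)c(C[C@H]2C(C)=CC[C@@H](C(C)C(=O)OCC[Si](C)(C)C)[C@]2(C)CCCCl)cc1OC | intermediate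
25 | key-step precursor: TMSE 2-[ring B cyclohexenyl]propanoate with 3-iodopropyl arm (C4 epimers) | Cc1cc(O[Si](C(C)C)(C(C)C)C(C)C)c(C[C@H]2C(C)=CC[C@@H](C(C)C(=O)OCC[Si](C)(C)C)[C@]2(C)CCCI)cc1OC | intermediate
26 | potassium ester enolate of 25 (C4 trigonal) | Cc1cc(O[Si](C(C)C)(C(C)C)C(C)C)c(C[C@H]2C(C)=CC[C@@H](C(C)=C([O-])OCC[Si](C)(C)C)[C@]2(C)CCCI)cc1OC.[K+] | intermediate
27 | key-step product: trans-decalin with 4β-CH3, 4α-CO2TMSE, 5α-H, 9α-H, 10β-CH3, C7=C8 and ArCH2 at C9 | Cc1cc(O[Si](C(C)C)(C(C)C)C(C)C)c(C[C@H]2C(C)=CC[C@@H]3[C@]2(C)CCC[C@@]3(C)C(=O)OCC[Si](C)(C)C)cc1OC | intermediate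
28 | phenol: 27 with the silyl ether cleaved (2-hydroxy-5-methoxy-4-methylbenzyl at C9) | Cc1cc(O)c(C[C@H]2C(C)=CC[C@@H]3[C@]2(C)CCC[C@@]3(C)C(=O)OCC[Si](C)(C)C)cc1OC | intermediate
29 | quinone monoketal: 4,4-dimethoxy-5-methylcyclohexa-2,5-dien-1-one carrying C11 at C2' | CC1=CC(=O)C(C[C@H]2C(C)=CC[C@@H]3[C@]2(C)CCC[C@@]3(C)C(=O)OCC[Si](C)(C)C)=CC1(OC)OC | intermediate
30 | 2',3'-epoxy ketone of 29 (epoxide oxygen α, C11 β) | CC1=CC(=O)[C@]2(C[C@H]3C(C)=CC[C@@H]4[C@]3(C)CCC[C@@]4(C)C(=O)OCC[Si](C)(C)C)O[C@@H]2C1(OC)OC | intermediate
31 | C1' alcohol of 30 (OH trans to epoxide oxygen), ketal intact | CC1=C[C@@H](O)[C@]2(C[C@H]3C(C)=CC[C@@H]4[C@]3(C)CCC[C@@]4(C)C(=O)OCC[Si](C)(C)C)O[C@@H]2C1(OC)OC | intermediate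
32 | 1'-hydroxy-2',3'-epoxy-4'-oxo enone | CC1=C[C@@H](O)[C@]2(C[C@H]3C(C)=CC[C@@H]4[C@]3(C)CCC[C@@]4(C)C(=O)OCC[Si](C)(C)C)O[C@@H]2C1=O | intermediate
33 | TMSE ester of the target (1',4'-diol, both OH trans to the epoxide) | CC1=C[C@@H](O)[C@]2(C[C@H]3C(C)=CC[C@@H]4[C@]3(C)CCC[C@@]4(C)C(=O)OCC[Si](C)(C)C)O[C@@H]2[C@H]1O | intermediate
34 | CNP0358222.2, the free C4 carboxylic acid | CC1=C[C@@H](O)[C@]2(C[C@H]3C(C)=CC[C@@H]4[C@]3(C)CCC[C@@]4(C)C(=O)O)O[C@@H]2[C@H]1O | target

**Step count and risks**

Total: 22 steps. Longest linear sequence: 20 steps (steps 3–22, from 7); the carvone branch is 18 steps (steps 1, 2, 7–22).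

Steps most likely to fail:

1. Step 15. Ring closure at the hindered tertiary enolate carbon may lose to elimination of HI, to proton transfer or to ketene formation from the ester enolate, or the facial selectivity at C4 may be poor. Fallback (acid-dianion alkylation in place of ester-enolate alkylation): from acid 23, NaI in acetone gives the iodo acid F1. Two equivalents of LiN(iPr)2 in THF/DMPU (−78 → 0 °C) form its dilithium enediolate, which cannot fragment to a ketene, is more nucleophilic at carbon and has an oxygen on either side of C4, so the same allylic-strain rotamer is enforced; 6-exo-tet closure gives the decalin acid F2. Mitsunobu esterification (2-(trimethylsilyl)ethanol, PPh3, DIAD), which forms the C–O bond at the unhindered alcohol carbon, returns to 27.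

2. Step 18. The peroxide addition may show poor facial selectivity, since the catalyst must override a remote chiral decalin, or may be slow at the α-substituted double bond. Fallback (auxiliary control in place of catalyst control): from 29, ketal exchange with (2R,4R)-pentane-2,4-diol (pyridinium p-toluenesulfonate, benzene, 60 °C) gives the C2-symmetric dioxane monoketal F3. Epoxidation with Ph3COOH and KN(SiMe3)2 (THF, −78 → −20 °C), directed by the axial methyl of the dioxane, gives the epoxy ketone F4; the antipodal diol serves if the other face is needed. Luche reduction as in step 19 gives the epoxy alcohol F5, and aqueous acid hydrolysis of the dioxane rejoins the route at 32.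

3. Step 10. The Mitsunobu displacement at the hindered C7 carbinol beside a tetrasubstituted alkene may give way to elimination to a diene, or the diazene may lose N2 without clean hydrogen transfer. Fallback (palladium hydride delivery in place of sigmatropic transfer): from 16, acetic formic anhydride and pyridine give the allylic formate F6. With Pd(OAc)2 and PBu3 in dioxane at 80 °C, zerovalent palladium ionises it anti to the leaving group, the formate ligand loses CO2, and the palladium hydride delivers hydrogen to the more substituted allyl terminus C9 from the α face, returning to 19.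

**Further compounds**

F1 | step 15 | iodo acid: 23 with the chloride exchanged for iodide (C4 epimers) | Cc1cc(O[Si](C(C)C)(C(C)C)C(C)C)c(C[C@H]2C(C)=CC[C@@H](C(C)C(=O)O)[C@]2(C)CCCI)cc1OC
F2 | step 15 | decalin acid: free C4 carboxylic acid corresponding to 27 | Cc1cc(O[Si](C(C)C)(C(C)C)C(C)C)c(C[C@H]2C(C)=CC[C@@H]3[C@]2(C)CCC[C@@]3(C)C(=O)O)cc1OC
F3 | step 18 | quinone monoketal of (2R,4R)-pentane-2,4-diol (spiro 1,3-dioxane in place of the dimethyl ketal of 29) | CC1=CC(=O)C(C[C@H]2C(C)=CC[C@@H]3[C@]2(C)CCC[C@@]3(C)C(=O)OCC[Si](C)(C)C)=CC15O[C@H](C)C[C@@H](C)O5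
F4 | step 18 | 2',3'-epoxy ketone of F3 (epoxide oxygen α) | CC1=CC(=O)[C@]2(C[C@H]3C(C)=CC[C@@H]4[C@]3(C)CCC[C@@]4(C)C(=O)OCC[Si](C)(C)C)O[C@@H]2C15O[C@H](C)C[C@@H](C)O5
F5 | step 18 | C1' alcohol of F4 (OH trans to the epoxide oxygen) | CC1=C[C@@H](O)[C@]2(C[C@H]3C(C)=CC[C@@H]4[C@]3(C)CCC[C@@]4(C)C(=O)OCC[Si](C)(C)C)O[C@@H]2C15O[C@H](C)C[C@@H](C)O5
F6 | step 10 | 7β-allylic formate of 16 | Cc1cc(O[Si](C(C)C)(C(C)C)C(C)C)c(CC2=C(C)[C@@H](OC=O)C[C@@H](C(C)=C)[C@]2(C)CCCCl)cc1OC
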